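**Retrosynthetic overview**
1. Lasiodiplactone A 16 ⇒ lactol 14: the pyran ring is closed last by making the aryl O‑12–C(ketal) bond with loss of the 12‑O‑methyl group (the proposed new step); the ketal centre follows oxolane C‑3.
2. 14 ⇒ benzylic bromide 9 + (S)‑4‑methyloxolan‑2‑one 11 (trans enolate alkylation, then MeLi); 11 ⇐ asymmetric hydrogenation of butenolide 10.
3. 9 ⇒ O‑methyllasiodiplodin 8 by bromomethylation at C‑11.
4. 8 ⇒ seco acid 7 by Mitsunobu macrolactonisation (C–O bond, inversion to 3R); 7 ⇒ toluic acid 5 + chloro alcohol 4, the latter from (S)‑propylene oxide 1.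
5. Ring order: arene (bought), 12‑membered lactone, oxolane (carried in from 11), pyran ketal ring last.

Assumption: the macrolide is numbered as in lasiodiplodin (C‑1 lactone carbonyl, C‑3 methyl carbinol, C‑11 the free arene CH next to the chain, C‑12 and C‑14 the oxygenated carbons), and in step 5 the BINAP antipode is the one that gives the (S)‑lactone.

**Route**

Step 1
Reactants: 1 (S)-2-methyloxirane; 2 1-bromo-5-chloropentane
Product: 4 (S)-8-chlorooctan-2-ol, via 5-chloropentylmagnesium bromide 3 (not isolated)
Conditions: Mg, THF, rt; then CuI (10 mol %), 1, −30 to 0 °C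
Reagents that add atoms: none
Why: CuI-catalysed Grignard opening of a terminal epoxide at its CH2 end (Mg inserts into C–Br, not C–Cl), so the (S) carbinol centre of 1 is carried over untouched.

Step 2
Reactants: 5 2,4-dimethoxy-6-methylbenzoic acid; 4 (S)-8-chlorooctan-2-ol
Product: 7 (S)-2-(8-hydroxynonyl)-4,6-dimethoxybenzoic acid, via dilithio benzylic dianion 6 (not isolated)
Conditions: LiN(i-Pr)2 (3.3 equiv), THF, DMPU, −78 °C to rt; aq HCl
Reagents that add atoms: none
Why: lateral (benzylic) lithiation of an ortho-toluic acid as its dianion and SN2 alkylation by the primary chloride; the carboxylate cannot self-condense and the stereocentre is remote.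

Step 3
Reactants: 7 (S)-2-(8-hydroxynonyl)-4,6-dimethoxybenzoic acid
Product: 8 (R)-O-methyllasiodiplodin [(3R)-12,14-dimethoxy-3-methyl-3,4,5,6,7,8,9,10-octahydro-1H-2-benzoxacyclododecin-1-one]
Conditions: PPh3, DIAD, toluene (2 mM), rt, slow addition of 7
Reagents that add atoms: none
Why: Mitsunobu macrolactonisation at high dilution; the hindered but acidic 2,6-disubstituted benzoate displaces the alkoxyphosphonium by SN2, inverting the (S) carbinol to the (3R) centre and closing the 12-membered ring.

Step 4
Reactants: 8 (R)-O-methyllasiodiplodin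
Product: 9 (3R)-11-(bromomethyl)-12,14-dimethoxy-3-methyl-3,4,5,6,7,8,9,10-octahydro-1H-2-benzoxacyclododecin-1-one
Conditions: (CH2O)n, 33% HBr in AcOH, AcOH, 40 °C; used crude
Reagents that add atoms: formaldehyde (as paraformaldehyde), C=O; hydrogen bromide, Br
Why: bromomethylation (Blanc-type electrophilic aromatic substitution) at C-11, the site para to 14-OMe and ortho to 12-OMe, while C-13 between the two methoxy groups is shielded, the same preference that 3,5-dimethoxytoluene and orsellinate ethers show.

Step 5
Reactants: 10 4-methylfuran-2(5H)-one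
Product: 11 (S)-4-methyloxolan-2-one
Conditions: H2 (100 atm), Ru(OAc)2(BINAP) (0.5 mol %, antipode that gives the (S)-lactone), CH2Cl2, 50 °C
Reagents that add atoms: none
Why: BINAP–ruthenium asymmetric hydrogenation of a β-substituted butenolide; the catalyst selects one alkene face and sets oxolane C-4 as (S).

Step 6
Reactants: 11 (S)-4-methyloxolan-2-one (1.3 equiv); 9 benzylic bromide
Product: 13 (3R)-12,14-dimethoxy-3-methyl-11-{[(3S,4S)-4-methyl-2-oxooxolan-3-yl]methyl}-3,4,5,6,7,8,9,10-octahydro-1H-2-benzoxacyclododecin-1-one, via lithium enolate 12 (not isolated)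
Conditions: LiN(i-Pr)2, THF, −78 °C; then 9, −78 to −30 °C
Reagents that add atoms: none
Why: lactone enolate alkylation (SN2 on the benzylic bromide); the electrophile enters anti to the C-4 methyl and gives the trans (3S,4S) lactone, and the di-ortho-substituted macrolactone is too hindered to be attacked at −78 °C.

Step 7
Reactants: 13 trans-benzyl lactone
Product: 14 (3R)-11-{[(3S,4S)-2-hydroxy-2,4-dimethyloxolan-3-yl]methyl}-12,14-dimethoxy-3-methyl-3,4,5,6,7,8,9,10-octahydro-1H-2-benzoxacyclododecin-1-one (lactol, both anomers, in equilibrium with the open γ-hydroxy methyl ketone)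
Conditions: MeLi (1.3 equiv), THF, −78 °C; AcOH quench at −78 °C
Reagents that add atoms: methyllithium, [Li]C
Why: single addition of MeLi to a γ-lactone, whose lithium lactolate is stable at −78 °C, while the hindered aryl ester does not react; C-3 and C-4 of the oxolane are untouched.

Step 8
Reactants: 14 lactol
Product: 16 lasiodiplactone A, via anomeric iodide 15 (not isolated)
Conditions: Me3SiI (1.5 equiv), CH2Cl2, −40 to 0 °C, 1 h; Et3N, MeOH quench
Reagents that add atoms: none
Why: Proposed new method: oxocarbenium-relayed demethylative ketalisation, in which Me3SiI turns the lactol into the tertiary anomeric iodide/oxocarbenium ion pair 15, the neighbouring 12-OMe oxygen adds to the cationic carbon through a six-membered transition state to give an aryl methyl oxonium ion, and iodide removes the methyl group by SN2 as MeI. This makes the aryl O–C(ketal) bond irreversibly and only at the methoxy group that can reach the cation, since the 14-OMe, the ester and simple aryl ethers are inert to Me3SiI below 0 °C. The ketal carbon is forced into the cis-fused (S) configuration by oxolane C-3, and the acidic medium lets C-3 settle in the arrangement expected to be more stable (4-methyl on the convex face), which is the one already set in step 6. The closest known reaction types are the opening of cyclic ethers by glycosyl iodides via glycosyl oxonium ions, neighbouring-group participation of aryl methoxy groups with loss of methyl halide, and demethylative iodocyclisation of ortho-alkynyl anisoles.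

**Compound list**
1 | (S)-2-methyloxirane [(S)-propylene oxide] | C[C@H]1CO1 | starting material
2 | 1-bromo-5-chloropentane | ClCCCCCBr | starting material
3 | 5-chloropentylmagnesium bromide | ClCCCCC[Mg]Br | intermediate (not isolated)
4 | (S)-8-chlorooctan-2-ol | C[C@H](O)CCCCCCCl | intermediate
5 | 2,4-dimethoxy-6-methylbenzoic acid | COc1cc(OC)c(C(=O)O)c(C)c1 | starting material
6 | dilithio benzylic dianion of 5 (lithium carboxylate, lithiated 6-methyl group) | [Li+].[Li+].[CH2-]c1cc(OC)cc(OC)c1C([O-])=O | intermediate (not isolated)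
7 | (S)-2-(8-hydroxynonyl)-4,6-dimethoxybenzoic acid | COc1cc(OC)c(C(=O)O)c(CCCCCCC[C@H](C)O)c1 | intermediate
8 | (R)-O-methyllasiodiplodin, (3R)-12,14-dimethoxy-3-methyl-3,4,5,6,7,8,9,10-octahydro-1H-2-benzoxacyclododecin-1-one | COc1cc(OC)c2c(c1)CCCCCCC[C@@H](C)OC2=O | intermediate
9 | (3R)-11-(bromomethyl)-12,14-dimethoxy-3-methyl-3,4,5,6,7,8,9,10-octahydro-1H-2-benzoxacyclododecin-1-one | COc1cc(OC)c2c(c1CBr)CCCCCCC[C@@H](C)OC2=O | intermediate
10 | 4-methylfuran-2(5H)-one | CC1=CC(=O)OC1 | starting material
11 | (S)-4-methyloxolan-2-one [(S)-β-methyl-γ-butyrolactone] | O=C1C[C@H](C)CO1 | intermediate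
12 | lithium enolate of 11 | [Li+].[O-]C1=C[C@H](C)CO1 | intermediate (not isolated)
13 | (3R)-12,14-dimethoxy-3-methyl-11-{[(3S,4S)-4-methyl-2-oxooxolan-3-yl]methyl}-3,4,5,6,7,8,9,10-octahydro-1H-2-benzoxacyclododecin-1-one (benzyl and methyl trans on the lactone) | COc1cc(OC)c2c(c1C[C@H]3[C@H](C)COC3=O)CCCCCCC[C@@H](C)OC2=O | intermediate
14 | (3R)-11-{[(3S,4S)-2-hydroxy-2,4-dimethyloxolan-3-yl]methyl}-12,14-dimethoxy-3-methyl-3,4,5,6,7,8,9,10-octahydro-1H-2-benzoxacyclododecin-1-one (lactol, C-2 of the oxolane unassigned) | COc1cc(OC)c2c(c1C[C@H]3[C@H](C)COC3(C)O)CCCCCCC[C@@H](C)OC2=O | intermediate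
15 | (3R)-11-{[(3S,4S)-2-iodo-2,4-dimethyloxolan-3-yl]methyl}-12,14-dimethoxy-3-methyl-3,4,5,6,7,8,9,10-octahydro-1H-2-benzoxacyclododecin-1-one (anomeric iodide, ion-paired with its oxocarbenium form) | COc1cc(OC)c2c(c1C[C@H]3[C@H](C)COC3(C)I)CCCCCCC[C@@H](C)OC2=O | intermediate (not isolated)
16 | lasiodiplactone A: (3R)-lasiodiplodin core in which O-12 and the C-11 methylene are bridged by a cis-fused oxolane ketal; oxolane C-2 (S, ketal, methyl), C-3 (S, bears the C-11 CH2), C-4 (S, methyl trans to that CH2) | COc1cc2c(c3c1C(=O)O[C@H](C)CCCCCCC3)C[C@H]1[C@H](C)CO[C@@]1(C)O2 | target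

**Step count**
Total: 8 steps. Longest linear sequence: 7 steps (steps 1, 2, 3, 4, 6, 7, 8); step 5 is a one-step side branch.

**Steps most likely to fail, each with a fallback**

Step 8 (proposed new step). Risks are a slow oxonium relay, opening of the oxolane by iodide, or attack on the wrong ether. The fallback uses known chemistry and sets out from lactol 14. NaSEt (5 equiv) in DMF at 110 °C removes the methyl group para to the lactone carbonyl by SN2 at methyl, the selectivity known for O-methyllasiodiplodin-type resorcylates. This gives the phenol lactol (3R)-12-hydroxy-11-{[(3S,4S)-2-hydroxy-2,4-dimethyloxolan-3-yl]methyl}-14-methoxy-3-methyl-3,4,5,6,7,8,9,10-octahydro-1H-2-benzoxacyclododecin-1-one F1. Camphorsulfonic acid (cat.) in CH2Cl2 over 4 Å sieves then closes the ketal under thermodynamic control, and the fallback comes back to the route at target 16.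

Step 4 (bromomethylation). Risks are attack at C-13, diarylmethane formation, and loss of the labile bromide. The fallback sets out from macrolide 8. Rieche formylation (Cl2CHOMe, TiCl4, CH2Cl2, −20 °C) gives the aldehyde (3R)-12,14-dimethoxy-3-methyl-1-oxo-3,4,5,6,7,8,9,10-octahydro-1H-2-benzoxacyclododecine-11-carbaldehyde F2, whose regiochemistry can be checked by NOE before going on. NaBH4 in MeOH gives the benzylic alcohol (3R)-11-(hydroxymethyl)-12,14-dimethoxy-3-methyl-3,4,5,6,7,8,9,10-octahydro-1H-2-benzoxacyclododecin-1-one F3. PBr3 in CH2Cl2 at 0 °C, made immediately before step 6, brings the fallback back to the route at bromide 9.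

Step 2 (dianion alkylation with the chloro alkoxide). Risks are a sluggish primary chloride and aggregation of the polyanions. The fallback replaces the alkylation–lactonisation pair by ring-closing metathesis and sets out from acid 5 and epoxide 1. Acid 5 with LiN(i-Pr)2 (2.2 equiv) and allyl bromide gives 2-(but-3-en-1-yl)-4,6-dimethoxybenzoic acid F4. Epoxide 1 with but-3-enylmagnesium bromide and CuI (cat.) gives (S)-hept-6-en-2-ol F5. Mitsunobu esterification (PPh3, DIAD, THF) joins them with inversion to (R)-hept-6-en-2-yl 2-(but-3-en-1-yl)-4,6-dimethoxybenzoate F6. Ring-closing metathesis with the second-generation Grubbs catalyst RuCl2(=CHPh)(PCy3)(H2IMes) in dilute CH2Cl2 at 40 °C gives the 7,8-unsaturated macrolide (3R)-12,14-dimethoxy-3-methyl-3,4,5,6,9,10-hexahydro-1H-2-benzoxacyclododecin-1-one F7 as an E/Z mixture. Hydrogenation (H2, Pd/C, EtOAc) brings the fallback back to the route at macrolide 8.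

**Further compounds**
F1 | step 8 | (3R)-12-hydroxy-11-{[(3S,4S)-2-hydroxy-2,4-dimethyloxolan-3-yl]methyl}-14-methoxy-3-methyl-3,4,5,6,7,8,9,10-octahydro-1H-2-benzoxacyclododecin-1-one | Oc1cc(OC)c2c(c1C[C@H]3[C@H](C)COC3(C)O)CCCCCCC[C@@H](C)OC2=O
F2 | step 4 | (3R)-12,14-dimethoxy-3-methyl-1-oxo-3,4,5,6,7,8,9,10-octahydro-1H-2-benzoxacyclododecine-11-carbaldehyde | COc1cc(OC)c2c(c1C=O)CCCCCCC[C@@H](C)OC2=O
F3 | step 4 | (3R)-11-(hydroxymethyl)-12,14-dimethoxy-3-methyl-3,4,5,6,7,8,9,10-octahydro-1H-2-benzoxacyclododecin-1-one | COc1cc(OC)c2c(c1CO)CCCCCCC[C@@H](C)OC2=O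
F4 | step 2 | 2-(but-3-en-1-yl)-4,6-dimethoxybenzoic acid | COc1cc(OC)c(C(=O)O)c(CCC=C)c1
F5 | step 2 | (S)-hept-6-en-2-ol | C[C@H](O)CCCC=C
F6 | step 2 | (R)-hept-6-en-2-yl 2-(but-3-en-1-yl)-4,6-dimethoxybenzoate | COc1cc(OC)c(C(=O)O[C@H](C)CCCC=C)c(CCC=C)c1
F7 | step 2 | (3R)-12,14-dimethoxy-3-methyl-3,4,5,6,9,10-hexahydro-1H-2-benzoxacyclododecin-1-one (E/Z mixture) | COc1cc(OC)c2c(c1)CCC=CCCC[C@@H](C)OC2=O
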